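L, the electrophile, meets E in each set-up below, and the question is how much Z comes out.

    E + G ⇌ E.G, settled at all times (K1 = 270 M⁻¹)
    2 E → E2 (k2 = 0.019 M⁻¹ h⁻¹)
    L + E → G + Z (k3 = 0.042 M⁻¹ h⁻¹)

| flask | L | E | time | remark |
|---|---|---|---|---|
| east | 0.10 M | 0.300 M (fed, over 1.25 d) | 2.5 d | a stirred flask in which E is dosed at a steady rate over 1.25 d without added volume, worked up at 2.5 d |
| north | 0.10 M | 0.300 M |  | a single well-mixed tank run continuously and read at steady state, 2.5 d in it on average |
| south | 0.10 M (fed, over 1.25 d) | 0.300 M | 2.5 d | all but L at the start; L goes in evenly over 1.25 d, the run ends at 2.5 d |
| west | 0.10 M | 0.300 M | 2.5 d | a closed flask charged with all of it at once and left for 2.5 d |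

- where a step has two of a species, its rate is k times that concentration squared, and two are used at each turn
- the stated concentrations are those of everything mixed, before any reaction; amounts are the same in each set-up
- the feed brings no volume worth counting
- run time (east): 2.5 d

- the set-up with the highest amount of Z at the outlet or at the end, in percent of the L put in ("none" if the first two lie within 2 percentage points) (east / north / south / west / none)
- amount of Z at the outlet or at the end, in percent of the L put in, east
- amount of Z at the outlet or at the end, in percent of the L put in, north
- amount of Z at the outlet or at the end, in percent of the L put in, south
- amount of Z at the outlet or at the end, in percent of the L put in, west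

Count turnovers, and begin with west, where E starts at its full charge. Set up a small table of counts over 2.5 d, with E taken at that charge.

First row, L: the turnover count, which is the rate constant of the step to Z times free E times the time, is the number of L lifetimes the run holds under pseudo-first-order decay. It comes to 0.756.

Second row, E: the same count for the pairing of E, with its factor 2, comes to 0.684.

Third row, G: the binding constant times E gives 81.0 bound G for each free G.

Read the first two rows together. The second is less than the first, yet of like size, so E does not stay at its charge over the run. Taken by itself, pairing has lowered E at the end of the run by the factor one plus the second row, and summing free E over the run cuts the turnover count to 0.576. That puts Z at 43.8% of the L put in.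

Now read the third row: at that ratio nearly all G is bound to an E, so each Z costs about 2 E. The count above leaves that cost out, so commit to a figure for west below 43.8%. Expect west to lead, the flask in which L and E both stand at their full charges from the start.

The forecast names west, with east 34%, north 30.3%, south 29.6% and west 38.7%, which is less than the figure above. Its ground: "West does best because L sees the most E for the full time".

The simulation gives east 34.0%, north 30.3%, south 29.7% and west 38.8%, so west leads.

Read the count back from L: west ends with 61.2% of its L, a count of 0.492, less than the 0.756 of the first row. Part of what holds Z down in west is the pairing of E, acting together with the time allowed: without pairing, Z in west rises from 38.8% to 46.3%, and tenfold time gives 76.5%. Carry the count to the tank in north, where E stands at 0.172 M: over the average 2.5 d it is 0.434. There the share of Z is the count over one plus the count, 30.3%, and the tank reads 30.3%.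

(All constants come from no measurement, and the outcome is calculated.)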